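**Retrosynthetic overview**
1. Target 8 ← 5-O-methyl ether 7 by hydrolysis of the last vinylogous methyl ester.
2. 7 ← 2-hydroxy-5-methoxy-1,4-benzoquinone 3 + hexadecanal 5: the ring–chain C–C bond is made by an intermolecular Knoevenagel-type aldol condensation at the enolic C3, with conjugate reduction by a Hantzsch ester in the same flask.
3. 3 ← 2,5-dimethoxy-1,4-benzoquinone 2 ← 2,5-dihydroxy-1,4-benzoquinone 1; the desymmetrisation leaves one nucleophilic ring carbon, so only mono-alkylation is possible. 5 ← hexadecan-1-ol 4.
4. Ring order: no ring is built; the single quinone ring is bought intact in 1.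

Assumption: the target has no stereocentre and no stereogenic double bond, so the constitution shown (n-hexadecyl chain, 16 carbons) is the one compound to be made.

**Route**

Step 1
Reactants: 1 2,5-dihydroxy-1,4-benzoquinone
Product: 2 2,5-dimethoxy-1,4-benzoquinone
Conditions: MeOH, conc. HCl (cat.), rt, 16 h; product filtered off
Reagents that add atoms: methanol, CO
Why: The hydroxyquinone is a doubly vinylogous carboxylic acid, so acid-catalysed Fischer-type esterification (conjugate addition of methanol, loss of water) etherifies both enol groups, and the sparingly soluble product crystallises out and drives the equilibrium.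

Step 2
Reactants: 2 2,5-dimethoxy-1,4-benzoquinone
Product: 3 2-hydroxy-5-methoxy-1,4-benzoquinone
Conditions: NaOH (1.1 equiv), THF/H2O, 0 °C to rt; then 1 M HCl to pH 2
Reagents that add atoms: sodium hydroxide, [Na+].[OH-]
Why: Hydroxide cleaves one vinylogous ester by conjugate addition–elimination (saponification), and the hydroxyquinone formed is at once deprotonated to a delocalised anion that uses up the base and resists a second attack, so the reaction stops at the mono-ether.

Step 3
Reactants: 4 hexadecan-1-ol
Product: 5 hexadecanal
Conditions: 2,2,6,6-tetramethylpiperidin-1-oxyl (TEMPO, 10 mol %), PhI(OAc)2 (1.1 equiv), CH2Cl2, rt; used fresh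
Reagents that add atoms: none
Why: Oxoammonium-mediated oxidation (TEMPO/PhI(OAc)2, Piancatelli–Margarita conditions) of a primary alcohol in an anhydrous medium stops cleanly at the aldehyde without over-oxidation to the acid.

Step 4
Reactants: 3 2-hydroxy-5-methoxy-1,4-benzoquinone; 5 hexadecanal
Product: 7 3-hexadecyl-2-hydroxy-5-methoxy-1,4-benzoquinone, via alkylidene trione 6 (not isolated)
Conditions: Hantzsch ester (diethyl 2,6-dimethyl-1,4-dihydropyridine-3,5-dicarboxylate, 1.1 equiv), L-proline (20 mol %), CH2Cl2, rt
Reagents that add atoms: none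
Why: Proline-mediated Knoevenagel-type aldol condensation of the enolic C3 of 3 (the only nucleophilic ring carbon, C6 being part of a vinylogous ester) with aldehyde 5 gives alkylidene trione 6, which is reduced at once by conjugate hydride transfer from the Hantzsch ester (three-component reductive alkylation, by analogy with 2-hydroxy-1,4-naphthoquinone); no stereocentre is formed.

Step 5
Reactants: 7 3-hexadecyl-2-hydroxy-5-methoxy-1,4-benzoquinone
Product: 8 3-hexadecyl-2,5-dihydroxy-1,4-benzoquinone
Conditions: 2 M aq. NaOH (5 equiv), EtOH, reflux; then 2 M HCl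
Reagents that add atoms: sodium hydroxide, [Na+].[OH-]
Why: Hot aqueous alkali cleaves the remaining vinylogous methyl ester by conjugate addition–elimination (saponification, the standard end game for 3-alkyl-2,5-dimethoxyquinones) and acidification frees the dihydroxyquinone, the saturated chain being inert and no stereocentre involved.

**Compound list**
1 | 2,5-dihydroxy-1,4-benzoquinone | O=C1C=C(O)C(=O)C=C1O | starting material
2 | 2,5-dimethoxy-1,4-benzoquinone | COC1=CC(=O)C(OC)=CC1=O | intermediate
3 | 2-hydroxy-5-methoxy-1,4-benzoquinone | COC1=CC(=O)C(O)=CC1=O | intermediate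
4 | hexadecan-1-ol | CCCCCCCCCCCCCCCCO | starting material
5 | hexadecanal | CCCCCCCCCCCCCCCC=O | intermediate
6 | alkylidene trione 3-hexadecylidene-5-methoxycyclohex-5-ene-1,2,4-trione (formed in the flask, E/Z not defined, no stereocentre) | CCCCCCCCCCCCCCCC=C1C(=O)C(=O)C=C(OC)C1=O | intermediate
7 | 3-hexadecyl-2-hydroxy-5-methoxy-1,4-benzoquinone | CCCCCCCCCCCCCCCCC1=C(O)C(=O)C=C(OC)C1=O | intermediate
8 | 3-hexadecyl-2,5-dihydroxy-1,4-benzoquinone (achiral) | CCCCCCCCCCCCCCCCC1=C(O)C(=O)C=C(O)C1=O | target

**Step count and risks**
Total steps: 5. Longest linear sequence: 4 (steps 1, 2, 4, 5); step 3 is a one-step side arm that joins at step 4.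

Most likely to fail, in order:

Step 4 (reductive alkylation). The alkylidene trione 6 may be trapped by a second molecule of 3 (Michael dimer), or proline may be lost by exchange with the methoxy group, before hydride transfer. Fallback: attach the chain by aryllithium alkylation instead. Setting out from 2, reduction with Na2S2O4 (EtOAc/H2O) gives 2,5-dimethoxybenzene-1,4-diol F1. O-Methylation (Me2SO4, K2CO3, acetone, reflux) gives 1,2,4,5-tetramethoxybenzene F2. Ortho-lithiation (n-BuLi, THF, 0 °C) gives (2,3,5,6-tetramethoxyphenyl)lithium F3, which is alkylated with 1-bromohexadecane to 3-hexadecyl-1,2,4,5-tetramethoxybenzene F4. Oxidative demethylation with (NH4)2Ce(NO3)6 (MeCN/H2O, 0 °C) gives 3-hexadecyl-2,5-dimethoxy-1,4-benzoquinone F5. Hydrolysis of both vinylogous esters (2 M NaOH, EtOH, reflux; HCl) comes back to the route at 8.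

Step 2 (mono-hydrolysis). If the reaction cannot be stopped cleanly and gives mixtures of 1, 2 and 3, drop the desymmetrisation and rely on statistical control. Setting out from 1, used in three- to four-fold excess, run the same L-proline/Hantzsch ester reductive alkylation with 5 in EtOH at 50 °C. The Knoevenagel intermediate 3-hexadecylidene-5-hydroxycyclohex-5-ene-1,2,4-trione F6 is reduced in the flask, and the sequence comes back to the route directly at 8. Excess 1 is removed by its insolubility in CH2Cl2, and the dialkylated by-product by crystallisation.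

Step 5 (final hydrolysis). Under alkali 7 is an unreactive anion, so the hydrolysis may be sluggish or degrade material on long heating. Fallback: cleave the ether at the hydroquinone level. Setting out from 7, reduction with Na2S2O4 (EtOAc/H2O) gives 3-hexadecyl-5-methoxybenzene-1,2,4-triol F7. BBr3 (CH2Cl2, −78 °C to rt) cleaves the aryl methyl ether to 3-hexadecylbenzene-1,2,4,5-tetrol F8. Stirring in air (EtOAc, aq. NaHCO3) re-oxidises it and comes back to the route at 8.

**Further compounds**
F1 | step 4 | 2,5-dimethoxybenzene-1,4-diol | COc1cc(O)c(OC)cc1O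
F2 | step 4 | 1,2,4,5-tetramethoxybenzene | COc1cc(OC)c(OC)cc1OC
F3 | step 4 | (2,3,5,6-tetramethoxyphenyl)lithium | [Li]c1c(OC)c(OC)cc(OC)c1OC
F4 | step 4 | 3-hexadecyl-1,2,4,5-tetramethoxybenzene | CCCCCCCCCCCCCCCCc1c(OC)c(OC)cc(OC)c1OC
F5 | step 4 | 3-hexadecyl-2,5-dimethoxy-1,4-benzoquinone | CCCCCCCCCCCCCCCCC1=C(OC)C(=O)C=C(OC)C1=O
F6 | step 2 | 3-hexadecylidene-5-hydroxycyclohex-5-ene-1,2,4-trione | CCCCCCCCCCCCCCCC=C1C(=O)C(=O)C=C(O)C1=O
F7 | step 5 | 3-hexadecyl-5-methoxybenzene-1,2,4-triol | CCCCCCCCCCCCCCCCc1c(O)c(O)cc(OC)c1O
F8 | step 5 | 3-hexadecylbenzene-1,2,4,5-tetrol | CCCCCCCCCCCCCCCCc1c(O)c(O)cc(O)c1O
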